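**Retrosynthetic overview** (locants follow 2,3-dihydro-1,4-benzodioxine numbering)
1. The (E)-propenal is attached last to C6 of ring A by a Heck reaction of an aryl bromide with acrolein diethyl acetal; the syringyl phenol travels as a TIPS ether and is freed in the final step.
2. The dioxane ring (ring B, the only ring made; both benzene rings are bought) is cut at C2–C3 and at O4–C4a. This gives O-silyl syringaldehyde and an α-(2-iodoaryloxy)acetyl 7-azaindoline amide, to be joined in one flask by an asymmetric aldol addition that runs on into an intramolecular Ullmann O-arylation: a (4+2) annulation that sets both stereocentres.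
3. Enabling feature: C2 lies between ring oxygen O1 and the CH2OH carbon, so with that carbon at the carboxamide level C2 is a glycolate α-carbon (latent enolate). C3 is a benzylic carbinol carbon (latent aldehyde carbon). O4 is bound to C4a, ortho to the O1-bearing C8a, so an ortho-iodide on the glycolate aryl ether lets the aldolate oxygen close a six-membered ring.
4. The donor comes from 4-bromo-2-methoxyphenol (iodination ortho to OH, then Williamson alkylation with N-chloroacetyl-7-azaindoline); the amide is reduced to CH2OH after the annulation.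

Key step: step 5

Assumption: the (R)-antipode of the bisphosphine is taken to direct the enolate to the Re face of aldehyde 8; should a pilot run show the opposite sense, the (S)-ligand is used and nothing else changes.

**Route**

Step 1
Reactants: 1 4-bromo-2-methoxyphenol
Product: 2 4-bromo-2-iodo-6-methoxyphenol
Conditions: N-iodosuccinimide (1.05 equiv), TsOH·H2O (10 mol %), MeCN, 0 °C to rt
Reagents that add atoms: N-iodosuccinimide, O=C1CCC(=O)N1I
Why: Electrophilic aromatic iodination in which the free hydroxyl is the strongest director and, its para position being blocked by bromine, sends iodine to the only free ortho position.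

Step 2
Reactants: 3 7-azaindoline (2,3-dihydro-1H-pyrrolo[2,3-b]pyridine); 4 chloroacetyl chloride
Product: 5 2-chloro-1-(2,3-dihydro-1H-pyrrolo[2,3-b]pyridin-1-yl)ethan-1-one
Conditions: K2CO3, CH2Cl2/H2O, 0 °C
Reagents that add atoms: none
Why: Schotten–Baumann N-acylation of the indoline-type NH, the acyl chloride being far more electrophilic than the alkyl chloride.

Step 3
Reactants: 2 4-bromo-2-iodo-6-methoxyphenol; 5 2-chloro-1-(2,3-dihydro-1H-pyrrolo[2,3-b]pyridin-1-yl)ethan-1-one
Product: 6 2-(4-bromo-2-iodo-6-methoxyphenoxy)-1-(2,3-dihydro-1H-pyrrolo[2,3-b]pyridin-1-yl)ethan-1-one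
Conditions: K2CO3, NaI (10 mol %), DMF, 50 °C
Reagents that add atoms: none
Why: Williamson ether synthesis, an SN2 displacement by the phenoxide on the α-halo amide assisted by Finkelstein exchange.

Step 4
Reactants: 7 syringaldehyde (4-hydroxy-3,5-dimethoxybenzaldehyde)
Product: 8 3,5-dimethoxy-4-[tri(propan-2-yl)silyloxy]benzaldehyde
Conditions: TIPSCl, imidazole, DMAP (cat.), DMF, 40 °C
Reagents that add atoms: chlorotri(propan-2-yl)silane (TIPSCl), CC(C)[Si](Cl)(C(C)C)C(C)C
Why: O-Silylation of the acidic phenol, which masks it as a base-stable ether so that the aldehyde stays electrophilic and the later benzylic aryl ether cannot open through a quinone methide.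

Step 5
Reactants: 6 2-(4-bromo-2-iodo-6-methoxyphenoxy)-1-(2,3-dihydro-1H-pyrrolo[2,3-b]pyridin-1-yl)ethan-1-one; 8 3,5-dimethoxy-4-[tri(propan-2-yl)silyloxy]benzaldehyde
Product: 10 [(2R,3S)-6-bromo-3-{3,5-dimethoxy-4-[tri(propan-2-yl)silyloxy]phenyl}-8-methoxy-2,3-dihydro-1,4-benzodioxin-2-yl](2,3-dihydro-1H-pyrrolo[2,3-b]pyridin-1-yl)methanone, via syn-aldol adduct 9 (not isolated)
Conditions: [Cu(CH3CN)4]PF6 (10 mol %), (R)-DTBM-SEGPHOS (12 mol %), 2-tert-butyl-1,1,3,3-tetramethylguanidine (10 mol %), THF, −40 °C; then CuI (10 mol %), 3,4,7,8-tetramethyl-1,10-phenanthroline (20 mol %), Cs2CO3 (1.5 equiv), toluene, 60 °C, same flask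
Reagents that add atoms: none
Why: Proposed new method: the monovalent copper–bisphosphine cation chelates the pyridine nitrogen and the amide oxygen of 6, the guanidine base removes the proton between the carbonyl group and the aryloxy oxygen, and the chelated Z-enolate adds to aldehyde 8 to give the copper aldolate of 9 (C2–C3 bond); after CuI, the phenanthroline and Cs2CO3 are added and the flask is warmed, this alkoxide oxygen binds copper, the ortho C–I bond adds oxidatively and C–O reductive elimination from trivalent copper closes the O4–C4a bond. The closest known reaction types are the direct catalytic asymmetric aldol reaction of α-heteroatom-substituted 7-azaindoline amides under soft Lewis acid/Brønsted base catalysis and the intramolecular Ullmann etherification of secondary alcohols, merged here into one (4+2) annulation that has not been run as a single operation on α-(2-haloaryloxy)acetamides. The 1,4-dioxane ring is closed by reductive elimination from a seven-membered cupracycle, formally a 6-exo ipso substitution of iodide at the aryl carbon by the aldolate oxygen. Both stereocentres arise in the aldol event: the chiral bisphosphine on copper selects the Re face of the aldehyde (C3, S) and the chelated Z-enolate enforces the syn relationship (C2, R at the amide level), and since the C–O coupling breaks no bond at either carbon the syn adduct maps onto the trans-2,3-disubstituted ring. The step needs iodide-over-bromide chemoselectivity, secured by the six-membered intramolecular closure at the more reactive ortho C–I bond, and it needs ring closure to outrun retro-aldol cleavage and dehydration, for which the weakly basic carbonate medium, the moderate temperature and an electron-rich ring A without an acceptor para to the ether oxygen (no Smiles scrambling) are chosen.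

Step 6
Reactants: 10 [(2R,3S)-6-bromo-3-{3,5-dimethoxy-4-[tri(propan-2-yl)silyloxy]phenyl}-8-methoxy-2,3-dihydro-1,4-benzodioxin-2-yl](2,3-dihydro-1H-pyrrolo[2,3-b]pyridin-1-yl)methanone
Product: 11 [(2S,3S)-6-bromo-3-{3,5-dimethoxy-4-[tri(propan-2-yl)silyloxy]phenyl}-8-methoxy-2,3-dihydro-1,4-benzodioxin-2-yl]methanol
Conditions: LiBH4 (3 equiv), MeOH (3 equiv), THF, 0 °C to rt
Reagents that add atoms: none
Why: Borohydride reduction of the activated N-acyl-7-azaindoline (an anilide-type amide with Weinreb-like chelation) to the primary alcohol with release of 7-azaindoline, under conditions that leave the aryl bromide, the silyl ether and both stereocentres untouched.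

Step 7
Reactants: 11 [(2S,3S)-6-bromo-3-{3,5-dimethoxy-4-[tri(propan-2-yl)silyloxy]phenyl}-8-methoxy-2,3-dihydro-1,4-benzodioxin-2-yl]methanol; 12 acrolein diethyl acetal (3,3-diethoxyprop-1-ene)
Product: 14 (2E)-3-[(2S,3S)-3-{3,5-dimethoxy-4-[tri(propan-2-yl)silyloxy]phenyl}-2-(hydroxymethyl)-8-methoxy-2,3-dihydro-1,4-benzodioxin-6-yl]prop-2-enal, via enal diethyl acetal 13 (not isolated)
Conditions: Pd(OAc)2 (3 mol %), nBu4NOAc, K2CO3, KCl, dry DMF, 90 °C; then 2 M HCl, rt
Reagents that add atoms: water, O
Why: Mizoroki–Heck arylation of the terminal alkene under ligand-free, acetate-buffered conditions that favour β-hydride elimination to the conjugated E-alkene, followed by acid hydrolysis of the acetal to the E-enal.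

Step 8
Reactants: 14 (2E)-3-[(2S,3S)-3-{3,5-dimethoxy-4-[tri(propan-2-yl)silyloxy]phenyl}-2-(hydroxymethyl)-8-methoxy-2,3-dihydro-1,4-benzodioxin-6-yl]prop-2-enal
Product: 15 bilagrewin, (2E)-3-[(2S,3S)-3-(4-hydroxy-3,5-dimethoxyphenyl)-2-(hydroxymethyl)-8-methoxy-2,3-dihydro-1,4-benzodioxin-6-yl]prop-2-enal
Conditions: TBAF, AcOH (1:1), THF, 0 °C
Reagents that add atoms: none
Why: Fluoride cleavage of the aryl silyl ether, buffered with acetic acid so that no free phenoxide builds up that could open the benzylic aryl ether through a quinone methide or add to the enal.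

**Compound list**
1 | 4-bromo-2-methoxyphenol | COc1cc(Br)ccc1O | starting material
2 | 4-bromo-2-iodo-6-methoxyphenol | COc1cc(Br)cc(I)c1O | intermediate
3 | 7-azaindoline (2,3-dihydro-1H-pyrrolo[2,3-b]pyridine) | C1Cc2cccnc2N1 | starting material
4 | chloroacetyl chloride | ClCC(Cl)=O | starting material
5 | 2-chloro-1-(2,3-dihydro-1H-pyrrolo[2,3-b]pyridin-1-yl)ethan-1-one | O=C(CCl)N1CCc2cccnc21 | intermediate
6 | 2-(4-bromo-2-iodo-6-methoxyphenoxy)-1-(2,3-dihydro-1H-pyrrolo[2,3-b]pyridin-1-yl)ethan-1-one | COc1cc(Br)cc(I)c1OCC(=O)N1CCc2cccnc21 | intermediate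
7 | syringaldehyde (4-hydroxy-3,5-dimethoxybenzaldehyde) | COc1cc(C=O)cc(OC)c1O | starting material
8 | 3,5-dimethoxy-4-[tri(propan-2-yl)silyloxy]benzaldehyde | COc1cc(C=O)cc(OC)c1O[Si](C(C)C)(C(C)C)C(C)C | intermediate
9 | (2R,3S)-2-(4-bromo-2-iodo-6-methoxyphenoxy)-1-(2,3-dihydro-1H-pyrrolo[2,3-b]pyridin-1-yl)-3-{3,5-dimethoxy-4-[tri(propan-2-yl)silyloxy]phenyl}-3-hydroxypropan-1-one (syn-aldol adduct, not isolated) | COc1cc([C@@H]([C@@H](Oc2c(I)cc(Br)cc2OC)C(=O)N2CCc3cccnc32)O)cc(OC)c1O[Si](C(C)C)(C(C)C)C(C)C | intermediate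
10 | [(2R,3S)-6-bromo-3-{3,5-dimethoxy-4-[tri(propan-2-yl)silyloxy]phenyl}-8-methoxy-2,3-dihydro-1,4-benzodioxin-2-yl](2,3-dihydro-1H-pyrrolo[2,3-b]pyridin-1-yl)methanone (trans) | COc1cc([C@@H]2Oc3cc(Br)cc(OC)c3O[C@H]2C(=O)N2CCc3cccnc32)cc(OC)c1O[Si](C(C)C)(C(C)C)C(C)C | intermediate
11 | [(2S,3S)-6-bromo-3-{3,5-dimethoxy-4-[tri(propan-2-yl)silyloxy]phenyl}-8-methoxy-2,3-dihydro-1,4-benzodioxin-2-yl]methanol | COc1cc([C@@H]2Oc3cc(Br)cc(OC)c3O[C@H]2CO)cc(OC)c1O[Si](C(C)C)(C(C)C)C(C)C | intermediate
12 | acrolein diethyl acetal (3,3-diethoxyprop-1-ene) | C=CC(OCC)OCC | starting material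
13 | [(2S,3S)-6-[(1E)-3,3-diethoxyprop-1-en-1-yl]-3-{3,5-dimethoxy-4-[tri(propan-2-yl)silyloxy]phenyl}-8-methoxy-2,3-dihydro-1,4-benzodioxin-2-yl]methanol (not isolated) | COc1cc([C@@H]2Oc3cc(/C=C/C(OCC)OCC)cc(OC)c3O[C@H]2CO)cc(OC)c1O[Si](C(C)C)(C(C)C)C(C)C | intermediate
14 | (2E)-3-[(2S,3S)-3-{3,5-dimethoxy-4-[tri(propan-2-yl)silyloxy]phenyl}-2-(hydroxymethyl)-8-methoxy-2,3-dihydro-1,4-benzodioxin-6-yl]prop-2-enal | COc1cc([C@@H]2Oc3cc(/C=C/C=O)cc(OC)c3O[C@H]2CO)cc(OC)c1O[Si](C(C)C)(C(C)C)C(C)C | intermediate
15 | bilagrewin, (2E)-3-[(2S,3S)-3-(4-hydroxy-3,5-dimethoxyphenyl)-2-(hydroxymethyl)-8-methoxy-2,3-dihydro-1,4-benzodioxin-6-yl]prop-2-enal | COc1cc([C@@H]2Oc3cc(/C=C/C=O)cc(OC)c3O[C@H]2CO)cc(OC)c1O | target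

**Step count**
Total: 8 steps. Longest linear sequence: 6 steps (steps 1, 3, 5, 6, 7, 8, from 4-bromo-2-methoxyphenol).

**Steps most likely to fail**

Step 5 (proposed new method). What may go wrong: retro-aldol equilibration of the aldolate during the warm O-arylation stage, eroding enantio- and diastereocontrol; dehydration of the aldolate; or enolate-driven ring opening of the product by β-elimination of the aryloxide. The fallback sets the stereocentres with a covalently bound auxiliary and closes the ring in a separate, known operation. It sets out from phenol 2. Alkylation with commercial (4R)-4-benzyl-3-(chloroacetyl)-1,3-oxazolidin-2-one (K2CO3, NaI, acetone, 50 °C) should give (4R)-4-benzyl-3-[(4-bromo-2-iodo-6-methoxyphenoxy)acetyl]-1,3-oxazolidin-2-one F1. An Evans boron aldol reaction with aldehyde 8 (Bu2BOTf, i-Pr2NEt, CH2Cl2, −78 to 0 °C) should give, through the Zimmerman–Traxler chair of the Z-boron enolate, the syn adduct (4R)-4-benzyl-3-[(2R,3S)-2-(4-bromo-2-iodo-6-methoxyphenoxy)-3-{3,5-dimethoxy-4-[tri(propan-2-yl)silyloxy]phenyl}-3-hydroxypropanoyl]-1,3-oxazolidin-2-one F2. LiBH4 (THF/H2O, 0 °C) should remove the auxiliary and give (1S,2S)-2-(4-bromo-2-iodo-6-methoxyphenoxy)-1-{3,5-dimethoxy-4-[tri(propan-2-yl)silyloxy]phenyl}propane-1,3-diol F3. TBSCl and imidazole (CH2Cl2, 0 °C) should silylate only the primary hydroxyl to give (1S,2S)-2-(4-bromo-2-iodo-6-methoxyphenoxy)-3-{[tert-butyl(dimethyl)silyl]oxy}-1-{3,5-dimethoxy-4-[tri(propan-2-yl)silyloxy]phenyl}propan-1-ol F4. Intramolecular Ullmann etherification (CuI, 3,4,7,8-tetramethyl-1,10-phenanthroline, Cs2CO3, toluene, 90 °C) through the free benzylic hydroxyl should give tert-butyl{[(2S,3S)-6-bromo-3-{3,5-dimethoxy-4-[tri(propan-2-yl)silyloxy]phenyl}-8-methoxy-2,3-dihydro-1,4-benzodioxin-2-yl]methoxy}dimethylsilane F5. PPTS in MeOH should then remove the alkyl TBS ether while sparing the aryl TIPS ether, so that the route is rejoined at alcohol 11.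

Step 6. What may go wrong: the hydride adduct of the chelating amide may persist as a stable tetrahedral intermediate and release the α-aryloxy aldehyde only on work-up, which would leave the reduction incomplete and expose C2 to epimerisation. The fallback replaces direct reduction by hydrolysis followed by a carboxylic acid reduction. It sets out from amide 10: LiOH/H2O2 (THF/H2O, 0 °C) should cleave the activated amide to (2R,3S)-6-bromo-3-{3,5-dimethoxy-4-[tri(propan-2-yl)silyloxy]phenyl}-8-methoxy-2,3-dihydro-1,4-benzodioxine-2-carboxylic acid F6, and BH3·SMe2 (THF, 0 °C to rt) should reduce the acid chemoselectively to alcohol 11, where the route is rejoined.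

Step 7. What may go wrong: β-hydride elimination towards the acetal carbon (leading to the saturated ester after hydrolysis), slow oxidative addition into the electron-rich aryl bromide, and partial loss of the aryl silyl ether in hot carbonate/DMF, which would expose a phenoxide to quinone-methide ring opening. The fallback fixes the alkene geometry in the coupling partner and runs at lower temperature. It sets out from bromide 11: Suzuki–Miyaura coupling with commercial (E)-2-(3,3-diethoxyprop-1-en-1-yl)-4,4,5,5-tetramethyl-1,3,2-dioxaborolane (Pd(dppf)Cl2, K3PO4, THF/H2O, 60 °C) should give acetal 13, and dilute HCl at rt should hydrolyse it to enal 14, where the route is rejoined.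

**Further compounds**
F1 | step 5 | (4R)-4-benzyl-3-[(4-bromo-2-iodo-6-methoxyphenoxy)acetyl]-1,3-oxazolidin-2-one | COc1cc(Br)cc(I)c1OCC(=O)N1[C@H](Cc2ccccc2)COC1=O
F2 | step 5 | (4R)-4-benzyl-3-[(2R,3S)-2-(4-bromo-2-iodo-6-methoxyphenoxy)-3-{3,5-dimethoxy-4-[tri(propan-2-yl)silyloxy]phenyl}-3-hydroxypropanoyl]-1,3-oxazolidin-2-one | COc1cc([C@@H]([C@@H](Oc2c(I)cc(Br)cc2OC)C(=O)N2[C@H](Cc3ccccc3)COC2=O)O)cc(OC)c1O[Si](C(C)C)(C(C)C)C(C)C
F3 | step 5 | (1S,2S)-2-(4-bromo-2-iodo-6-methoxyphenoxy)-1-{3,5-dimethoxy-4-[tri(propan-2-yl)silyloxy]phenyl}propane-1,3-diol | COc1cc([C@@H]([C@@H](Oc2c(I)cc(Br)cc2OC)CO)O)cc(OC)c1O[Si](C(C)C)(C(C)C)C(C)C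
F4 | step 5 | (1S,2S)-2-(4-bromo-2-iodo-6-methoxyphenoxy)-3-{[tert-butyl(dimethyl)silyl]oxy}-1-{3,5-dimethoxy-4-[tri(propan-2-yl)silyloxy]phenyl}propan-1-ol | COc1cc([C@@H]([C@@H](Oc2c(I)cc(Br)cc2OC)CO[Si](C)(C)C(C)(C)C)O)cc(OC)c1O[Si](C(C)C)(C(C)C)C(C)C
F5 | step 5 | tert-butyl{[(2S,3S)-6-bromo-3-{3,5-dimethoxy-4-[tri(propan-2-yl)silyloxy]phenyl}-8-methoxy-2,3-dihydro-1,4-benzodioxin-2-yl]methoxy}dimethylsilane | COc1cc([C@@H]2Oc3cc(Br)cc(OC)c3O[C@H]2CO[Si](C)(C)C(C)(C)C)cc(OC)c1O[Si](C(C)C)(C(C)C)C(C)C
F6 | step 6 | (2R,3S)-6-bromo-3-{3,5-dimethoxy-4-[tri(propan-2-yl)silyloxy]phenyl}-8-methoxy-2,3-dihydro-1,4-benzodioxine-2-carboxylic acid | COc1cc([C@@H]2Oc3cc(Br)cc(OC)c3O[C@H]2C(=O)O)cc(OC)c1O[Si](C(C)C)(C(C)C)C(C)C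
F0 | step 7 | none | none
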